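What the impurity leaves over of the catalyst is what you should count. At 0.25 mM the impurity is charged in less than the 1.2 mM of free catalyst in the new flask. Treat it as an irreversible active-site titrant, one catalyst lost per impurity. It is then the limiting reagent of that side reaction, and its balance gives the working catalyst, charged catalyst minus charged impurity: 0.950 mM in the new flask.

| flask | starting material | second substrate | coupling partner | free catalyst | impurity | remark | time |
|---|---|---|---|---|---|---|---|
| teal | 0.050 M | 0.050 M (in portions, 3) | 0.090 M | 0.80 mM | 0.25 mM | run made earlier; portions every 40 min |  |
| blue | 0.050 M | 0.050 M (in portions, 3) | 0.090 M | 1.8 mM | 0.25 mM | run made earlier; portions every 40 min |  |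
| flask | 0.050 M | 0.0500 M (in portions, 3) | 0.0900 M | 1.2 mM | 0.25 mM | the portions of second substrate follow each other after 40 min, the first at the start | 50 h |

- teal (time / h: target / %, starting material / %): 4.00: 65, 29; 8.00: 81, 9; 15.0: 87, 0; 25.0: 86, 3; 48.0: 90, 0
- blue (time / h: target / %, starting material / %): 4.00: 86, 2; 12.0: 99, 0; 25.0: 95, 0; 40.0: 95, 3; 48.0: 96, 1

(scatter of a reading: 2 percentage points)

* amount of target in percent of the starting material charged, at 5.0 h, 20 h and 50 h



The same subtraction gives 0.550 mM for the teal run and 1.55 mM for the blue run. Take the loss of starting material as pseudo-first-order. The teal reading at 8.00 h gives 0.301 /h, or 547 /M/h per unit of working catalyst.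

Carried to the blue run, this leaves 3.36% of the starting material at 4.00 h, while scaling by charged catalyst leaves 6.66%. The single reading of 2%, good to 2 percentage points, lies closer to the first.

Now the yield. The late target readings average 87.7% in the teal run and 96.2% in the blue run. Suppose a leak independent of catalyst competes with a path proportional to working catalyst. Then lost over target equals g divided by working catalyst, where g is the working catalyst at which the two paths run equally. The teal run reads 0.0774 mM and the blue run 0.0604 mM, with the scatter of their readings, and their mean is 0.0689 mM.

For the new flask this reckons a plateau of 93.2%. The constant read from the teal run reckons its decay constant at 0.520 /h, which leaves 7.43% of the starting material at 5.0 h. My reckoning is therefore 86.3% at 5.0 h and 93.2% at both 20 h and 50 h.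

The forecast, calling the loss “a selectivity matter that shrinks with more catalyst”, gives 83%, 92% and 93%, lower than my figure at 5.0 h.

The new flask gives 86.0%, 93.0% and 93.0%, by these equations:

    second substrate + free catalyst ⇌ catalyst intermediate B (K = 8.30 /M, k = 165 /M/h)
    starting material + coupling partner → uncatalysed product (k = 0.603 /M/h)
    coupling partner + catalyst intermediate B → free catalyst + second product (k = 106 /M/h)
    free catalyst + impurity → spent catalyst (k = 21600 /M/h)
    coupling partner + catalyst intermediate A → free catalyst + target (k = 761 /M/h)
    starting material + free catalyst ⇌ catalyst intermediate A (K = 50.6 /M, k = 1360 /M/h)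

At 25.0 h the new flask holds 93.0% of target beside 6.96% of uncatalysed product, formed from starting material and coupling partner without catalyst. The working catalyst 0.950 mM reckoned for the new flask is 79.2% of its catalyst charge. At 50.0 h in the new flask, with catalyst intermediate A at 0%, free catalyst at 66.6% and catalyst intermediate B at 12.6% make 79.2% of the catalyst charged, beside spent catalyst at 20.8%.

(The data are calculated on assumed constants; the scatter is artificial.)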